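Ring A is disconnected at C3–C4. The key step exploits that the oxygen-bearing C3 and the methyl-bearing C4 are neighbours in ring A: an ester carbon (C3) on the C10 arm and a vinyl group on C5 (C4=C15) are joined by titanium into a cyclopropanol, which closes ring A (C3–C4) and a temporary C3–C15 bond in one operation. Base later cuts C3–C15, so that C15 becomes the C4 methyl and C3 a ketone. The precursor is a ring B cyclohexene with quaternary C5 (methyl, vinyl), the methyl propanoate arm on C10, a C8 dimethyl ketal and the C9 ketone masked as silyl enol ether, which keeps C10 trigonal until the decalin exists.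

Key step: step 6

Conventions: all ring compounds carry the numbering of the target skeleton. Ring A = C1–C2–C3–C4–C5–C10, ring B = C5–C6–C7–C8–C9–C10, C14 = methyl on C5, C15 = carbon on C4 (vinyl CH2, then cyclopropane CH2, then methyl). β is the face of C14, α the opposite face. Tigloyl = (E)-2-methylbut-2-enoyl, senecioyl = 3-methylbut-2-enoyl.

Target as read from its SMILES: trans-decalin (10α-H), 3α-tigloyloxy, 4β-methyl, 5β-methyl, 7α-isopropenyl, 8-ketone, 9α-senecioyloxy; every substituent except C14 is equatorial; descriptors 3R,4R,5R,7S,9S,10R.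

Remark on the chemistry: methyl and vinyl on C5 are too alike in size to direct a stereocentre at C10 in a monocyclic ketone, so C10 is left trigonal in the precursor and is set, together with the ring fusion, by equilibration in the decalin (step 7).

Step 1
Reactants: 1 2-methoxy-5-methylphenol; 2 methanol
Product: 3 6,6-dimethoxy-3-methylcyclohexa-2,4-dien-1-one
Conditions: PhI(OAc)2 (1.1 equiv), MeOH, −10 → 0 °C; cold filtration through basic alumina, used at once
Reagents that add atoms: methanol, CO
Why: Oxidative dearomatisation of a 2-methoxyphenol by the trivalent iodine reagent places methanol on the methoxy-bearing carbon and gives the o-quinone monoketal (no stereocentre), which is carried on cold before it can dimerise.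

Step 2
Reactants: 3 6,6-dimethoxy-3-methylcyclohexa-2,4-dien-1-one
Product: 4 6,6-dimethoxy-3-methylcyclohex-2-en-1-one
Conditions: H2 (1 atm), RhCl(PPh3)3 (5 mol%), benzene–MeOH, 0 → 23 °C
Reagents that add atoms: none
Why: Homogeneous catalytic hydrogenation with the monovalent rhodium complex saturates only the unhindered cis-disubstituted C4=C5 bond of the dienone and leaves the trisubstituted C2=C3 enone bond (no stereocentre formed).

Step 3
Reactants: 4 6,6-dimethoxy-3-methylcyclohex-2-en-1-one; 5 vinylmagnesium bromide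
Product: 7 (S)-2,2-dimethoxy-5-methyl-5-vinylcyclohexan-1-one, via magnesium enolate 6 (not isolated)
Conditions: Cu(OTf)2 (3 mol%), enantiopure N-aryl-N′-(2-hydroxyalkyl)imidazolinium hexafluorophosphate (carbene precursor, 4 mol%), slow addition of the Grignard reagent, Et2O, −30 °C; then aq NH4Cl
Reagents that add atoms: vinylmagnesium bromide, C=C[Mg]Br
Why: Copper-catalysed asymmetric conjugate addition of a Grignard reagent to a 3-methylcyclohexenone creates the quaternary C5, whose configuration is dictated by the chiral carbene–copper complex (ligand enantiomer chosen for the S ketone), and protonation of the enolate gives the ketone.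

Step 4
Reactants: 7 (S)-2,2-dimethoxy-5-methyl-5-vinylcyclohexan-1-one; 8 methyl acrylate
Product: 9 methyl 3-[(6R)-3,3-dimethoxy-6-methyl-2-oxo-6-vinylcyclohexyl]propanoate (both epimers at C10)
Conditions: t-BuOK (10 mol%), t-BuOH–THF, 0 → 23 °C
Reagents that add atoms: methyl acrylate, C=CC(=O)OC
Why: Base-catalysed Michael addition can take place only at C10, since the other α-carbon is the ketal carbon, and a second addition is blocked by the quaternary C5 next to it, while the configuration of the new C10 centre is left open because it becomes trigonal again in step 5.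

Step 5
Reactants: 9 methyl 3-[(6R)-3,3-dimethoxy-6-methyl-2-oxo-6-vinylcyclohexyl]propanoate; 10 triethylsilyl trifluoromethanesulfonate
Product: 11 methyl 3-[(6R)-3,3-dimethoxy-6-methyl-2-(triethylsilyloxy)-6-vinylcyclohex-1-en-1-yl]propanoate
Conditions: Et3SiOTf (1.3 equiv), Et3N, CH2Cl2, 0 → 23 °C
Reagents that add atoms: triethylsilyl trifluoromethanesulfonate, CC[Si](CC)(CC)OS(=O)(=O)C(F)(F)F
Why: Silyl enol ether formation by soft enolisation converts the ketone into its only possible enol ether (C9=C10), which removes the C10 stereocentre and shields the C9 carbonyl from the organometallic reagents of step 6, while the less basic ester is not silylated.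

Step 6
Reactants: 11 methyl 3-[(6R)-3,3-dimethoxy-6-methyl-2-(triethylsilyloxy)-6-vinylcyclohex-1-en-1-yl]propanoate
Product: 14 (3S,4R,5R)-8,8-dimethoxy-9-(triethylsilyloxy)-3,15-cyclo-11,12,13-trinoreremophil-9-en-3-ol, via titanacyclopropane 12 (not isolated), via oxatitanacyclopentane 13 (not isolated)
Conditions: Ti(OiPr)4 (1.5 equiv), c-C6H11MgCl (5 equiv, added over 4 h), THF–Et2O, 23 °C; then aq NH4Cl
Reagents that add atoms: none
Why: Two equivalents of cyclohexylmagnesium chloride turn Ti(OiPr)4 into a dialkyltitanium that loses cyclohexane to give the cyclohexene complex of divalent titanium (a titanacyclopropane), and ligand exchange moves the metal to the monosubstituted C4=C15 vinyl group (12). The ester carbonyl then inserts into the Ti–C4 bond, which forms C3–C4 and closes ring A in the 6-exo-trig mode (13); methoxide passes to titanium and the remaining Ti–C15 bond adds to the C3 carbonyl in the 3-exo-trig mode, closing the cyclopropane as its titanium alkoxide. The closest known reaction type is the intramolecular Kulinkovich cyclopropanation of ω-alkenyl esters by ligand exchange, applied here to a vinyl group on a quaternary carbon. C3 and C4 are necessarily cis on the three-membered ring and the C4 face is set by the quaternary C5, with C15 expected on the side of C14 because the titanium-bearing carbon turns away from the C6 methylene, while the other C4 epimer would converge in step 7. The step needs exchange at the vinyl group to outrun attack on the ester by the Grignard reagent or by the cyclohexene complex; the monosubstituted alkene (the tetrasubstituted enol ether cannot exchange), the slow Grignard addition and the fixed proximity of arm and vinyl group on the neighbouring trigonal C10 and C5 secure this.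

Step 7
Reactants: 14 (3S,4R,5R)-8,8-dimethoxy-9-(triethylsilyloxy)-3,15-cyclo-11,12,13-trinoreremophil-9-en-3-ol
Product: 15 (4R,5R,10R)-8,8-dimethoxy-4β,5β-dimethyl-trans-decalin-3,9-dione
Conditions: KOH (3 equiv), MeOH–THF, 23 → 40 °C
Reagents that add atoms: none
Why: Base-induced strain-release opening of the cyclopropanol cuts C3–C15 toward the primary carbanion (C15 becomes the C4 methyl and C3 the ketone), methanolysis of the silyl enol ether frees the C9 ketone, and enolisation then equilibrates C4 toward the equatorial β-methyl (a minor 4α-epimer being returned to the same base) and C10 toward the trans ring fusion (10α-H).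

Step 8
Reactants: 15 (4R,5R,10R)-8,8-dimethoxy-4β,5β-dimethyl-trans-decalin-3,9-dione
Product: 17 (3S,4R,5R,9S,10R)-8,8-dimethoxy-4β,5β-dimethyl-trans-decalin-3β,9α-diol, via 3β-hydroxy ketone 16 (not isolated)
Conditions: LiBH(s-Bu)3 (1.1 equiv), THF, −78 °C; then MeOH, CeCl3·7H2O, NaBH4, −78 → 23 °C
Reagents that add atoms: none
Why: The bulky borohydride reduces the less hindered C3 ketone from the α face, away from the axial C14 methyl, to the axial 3β-alcohol and spares the C9 ketone flanked by the ketal carbon and the ring fusion, which the small hydride of the Luche reduction then attacks axially, anti to the axial C8–OMe bond, to give the equatorial 9α-alcohol.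

Step 9
Reactants: 17 (3S,4R,5R,9S,10R)-8,8-dimethoxy-4β,5β-dimethyl-trans-decalin-3β,9α-diol; 18 tiglic acid
Product: 19 (3R,4R,5R,9S,10R)-9α-hydroxy-8,8-dimethoxy-4β,5β-dimethyl-trans-decalin-3α-yl (E)-2-methylbut-2-enoate
Conditions: PPh3, DIAD, tiglic acid (1.5 equiv), toluene–THF, 0 → 23 °C
Reagents that add atoms: tiglic acid, C/C=C(\C)C(=O)O
Why: The Mitsunobu reaction displaces the activated axial 3β-oxygen by tiglate with inversion (SN2 from the α face) to give the equatorial 3α-ester, while the C9 hydroxyl between the ketal carbon and the ring fusion is too hindered to be activated or displaced.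

Step 10
Reactants: 19 (3R,4R,5R,9S,10R)-9α-hydroxy-8,8-dimethoxy-4β,5β-dimethyl-trans-decalin-3α-yl (E)-2-methylbut-2-enoate; 20 water
Product: 21 (3R,4R,5R,9S,10R)-9α-hydroxy-4β,5β-dimethyl-8-oxo-trans-decalin-3α-yl (E)-2-methylbut-2-enoate
Conditions: p-TsOH·H2O (10 mol%), acetone–H2O, 23 → 40 °C
Reagents that add atoms: water, O
Why: Acid-catalysed hydrolysis of the dimethyl ketal frees the C8 ketone, and the mild acid leaves the tiglate and the equatorial C9 carbinol untouched (no stereocentre formed).

Step 11
Reactants: 21 (3R,4R,5R,9S,10R)-9α-hydroxy-4β,5β-dimethyl-8-oxo-trans-decalin-3α-yl (E)-2-methylbut-2-enoate; 22 tert-butyldimethylsilyl trifluoromethanesulfonate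
Product: 23 (3R,4R,5R,9S,10R)-9α-(tert-butyldimethylsilyloxy)-4β,5β-dimethyl-8-oxo-trans-decalin-3α-yl (E)-2-methylbut-2-enoate
Conditions: t-BuMe2SiOTf (1.2 equiv), 2,6-lutidine, CH2Cl2, −78 → −40 °C
Reagents that add atoms: tert-butyldimethylsilyl trifluoromethanesulfonate, CC(C)(C)[Si](C)(C)OS(=O)(=O)C(F)(F)F
Why: Silylation of the secondary alcohol protects O9 for the enolate chemistry of step 12 and steers enolisation of the C8 ketone away from C9, the weak pyridine base at low temperature leaving the ketone itself unsilylated (no stereocentre changed).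

Step 12
Reactants: 23 (3R,4R,5R,9S,10R)-9α-(tert-butyldimethylsilyloxy)-4β,5β-dimethyl-8-oxo-trans-decalin-3α-yl (E)-2-methylbut-2-enoate; 24 2-bromopropene
Product: 25 (3R,4R,5R,7S,9S,10R)-9α-(tert-butyldimethylsilyloxy)-7α-isopropenyl-4β,5β-dimethyl-8-oxo-trans-decalin-3α-yl (E)-2-methylbut-2-enoate
Conditions: Pd2(dba)3 (2.5 mol%), P(t-Bu)3 (6 mol%), LiN(SiMe3)2 (2.1 equiv), toluene–THF, 23 → 50 °C; AcOH quench at −78 °C
Reagents that add atoms: 2-bromopropene, C=C(C)Br
Why: In this palladium-catalysed α-alkenylation of a ketone enolate the amide base enolises C8 toward C7 (C9 carries the silyloxy group and its axial hydrogen lies under C14), the alkenylpalladium bromide from oxidative addition to zerovalent palladium couples at C7, and protonation on quench leaves the isopropenyl group in the equatorial 7α position, the stable one next to the ketone.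

Step 13
Reactants: 25 (3R,4R,5R,7S,9S,10R)-9α-(tert-butyldimethylsilyloxy)-7α-isopropenyl-4β,5β-dimethyl-8-oxo-trans-decalin-3α-yl (E)-2-methylbut-2-enoate
Product: 26 (3R,4R,5R,7S,9S,10R)-9α-hydroxy-7α-isopropenyl-4β,5β-dimethyl-8-oxo-trans-decalin-3α-yl (E)-2-methylbut-2-enoate
Conditions: HF·pyridine, pyridine–THF, 0 → 23 °C
Reagents that add atoms: none
Why: Fluoride-mediated desilylation under weakly acidic buffered conditions frees O9 without the base that could move the C11=C12 bond into conjugation or epimerise C7 and C9 (no stereocentre changed).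

Step 14
Reactants: 26 (3R,4R,5R,7S,9S,10R)-9α-hydroxy-7α-isopropenyl-4β,5β-dimethyl-8-oxo-trans-decalin-3α-yl (E)-2-methylbut-2-enoate; 27 3-methylbut-2-enoic acid
Product: 28 (3R,4R,5R,7S,9S,10R)-7α-isopropenyl-4β,5β-dimethyl-9α-(3-methylbut-2-enoyloxy)-8-oxo-trans-decalin-3α-yl (E)-2-methylbut-2-enoate (target)
Conditions: N,N′-dicyclohexylcarbodiimide (1.5 equiv), DMAP (10 mol%), CH2Cl2, 0 → 23 °C
Reagents that add atoms: 3-methylbut-2-enoic acid, CC(C)=CC(=O)O
Why: Steglich esterification acylates O9 with retention at C9, and activation of the acid by the carbodiimide avoids the acid chloride and amine base that could shift the senecioate double bond out of conjugation through a vinylketene.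

Compound list

1 | 2-methoxy-5-methylphenol | COc1ccc(C)cc1O | starting material
2 | methanol | CO | starting material
3 | 6,6-dimethoxy-3-methylcyclohexa-2,4-dien-1-one | CC1=CC(=O)C(OC)(OC)C=C1 | intermediate
4 | 6,6-dimethoxy-3-methylcyclohex-2-en-1-one | CC1=CC(=O)C(OC)(OC)CC1 | intermediate
5 | vinylmagnesium bromide | C=C[Mg]Br | starting material
6 | bromomagnesium enolate of 7 (R at the quaternary carbon) | C=C[C@@]1(C)CCC(OC)(OC)C(O[Mg]Br)=C1 | intermediate
7 | (S)-2,2-dimethoxy-5-methyl-5-vinylcyclohexan-1-one | C=C[C@@]1(C)CCC(OC)(OC)C(=O)C1 | intermediate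
8 | methyl acrylate | C=CC(=O)OC | starting material
9 | methyl 3-[(6R)-3,3-dimethoxy-6-methyl-2-oxo-6-vinylcyclohexyl]propanoate, both epimers at C10 | COC(=O)CCC1C(=O)C(OC)(OC)CC[C@]1(C)C=C | intermediate
10 | triethylsilyl trifluoromethanesulfonate | CC[Si](CC)(CC)OS(=O)(=O)C(F)(F)F | starting material
11 | methyl 3-[(6R)-3,3-dimethoxy-6-methyl-2-(triethylsilyloxy)-6-vinylcyclohex-1-en-1-yl]propanoate (precursor of the key step) | COC(=O)CCC1=C(O[Si](CC)(CC)CC)C(OC)(OC)CC[C@]1(C)C=C | intermediate
12 | titanacyclopropane: Ti(OiPr)2 bound to C4 and C15 of 11 | COC(=O)CCC1=C(O[Si](CC)(CC)CC)C(OC)(OC)CC[C@]1(C)C1C[Ti]1(OC(C)C)OC(C)C | intermediate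
13 | oxatitanacyclopentane Ti–O–C3(OMe)–C4–C15, ring A closed | COC12CCC3=C(O[Si](CC)(CC)CC)C(OC)(OC)CC[C@]3(C)C1C[Ti](OC(C)C)(OC(C)C)O2 | intermediate
14 | (3S,4R,5R)-8,8-dimethoxy-9-(triethylsilyloxy)-3,15-cyclo-11,12,13-trinoreremophil-9-en-3-ol: ring A closed, cyclopropane C3–C4–C15 with C15 on the β face, 3-OH, C9=C10 silyl enol ether, C8 dimethyl ketal | O[C@]12CCC3=C(O[Si](CC)(CC)CC)C(OC)(OC)CC[C@]3(C)[C@H]1C2 | intermediate
15 | (4R,5R,10R)-8,8-dimethoxy-4β,5β-dimethyl-trans-decalin-3,9-dione (10α-H) | COC1(OC)CC[C@]2(C)[C@@H](C)C(=O)CC[C@H]2C1=O | intermediate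
16 | (3S,4R,5R,10R)-3β-hydroxy-8,8-dimethoxy-4β,5β-dimethyl-trans-decalin-9-one | COC1(OC)CC[C@]2(C)[C@@H](C)[C@@H](O)CC[C@H]2C1=O | intermediate
17 | (3S,4R,5R,9S,10R)-8,8-dimethoxy-4β,5β-dimethyl-trans-decalin-3β,9α-diol | COC1(OC)CC[C@]2(C)[C@@H](C)[C@@H](O)CC[C@H]2[C@@H]1O | intermediate
18 | tiglic acid, (E)-2-methylbut-2-enoic acid | C/C=C(\C)C(=O)O | starting material
19 | (3R,4R,5R,9S,10R)-9α-hydroxy-8,8-dimethoxy-4β,5β-dimethyl-trans-decalin-3α-yl (E)-2-methylbut-2-enoate | COC1(OC)CC[C@]2(C)[C@@H](C)[C@H](OC(=O)/C(C)=C/C)CC[C@H]2[C@@H]1O | intermediate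
20 | water | O | starting material
21 | (3R,4R,5R,9S,10R)-9α-hydroxy-4β,5β-dimethyl-8-oxo-trans-decalin-3α-yl (E)-2-methylbut-2-enoate | O=C1CC[C@]2(C)[C@@H](C)[C@H](OC(=O)/C(C)=C/C)CC[C@H]2[C@@H]1O | intermediate
22 | tert-butyldimethylsilyl trifluoromethanesulfonate | CC(C)(C)[Si](C)(C)OS(=O)(=O)C(F)(F)F | starting material
23 | (3R,4R,5R,9S,10R)-9α-(tert-butyldimethylsilyloxy)-4β,5β-dimethyl-8-oxo-trans-decalin-3α-yl (E)-2-methylbut-2-enoate | O=C1CC[C@]2(C)[C@@H](C)[C@H](OC(=O)/C(C)=C/C)CC[C@H]2[C@@H]1O[Si](C)(C)C(C)(C)C | intermediate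
24 | 2-bromopropene | C=C(C)Br | starting material
25 | (3R,4R,5R,7S,9S,10R)-9α-(tert-butyldimethylsilyloxy)-7α-isopropenyl-4β,5β-dimethyl-8-oxo-trans-decalin-3α-yl (E)-2-methylbut-2-enoate | C=C(C)[C@@H]1C[C@]2(C)[C@@H](C)[C@H](OC(=O)/C(C)=C/C)CC[C@H]2[C@H](O[Si](C)(C)C(C)(C)C)C1=O | intermediate
26 | (3R,4R,5R,7S,9S,10R)-9α-hydroxy-7α-isopropenyl-4β,5β-dimethyl-8-oxo-trans-decalin-3α-yl (E)-2-methylbut-2-enoate | C=C(C)[C@@H]1C[C@]2(C)[C@@H](C)[C@H](OC(=O)/C(C)=C/C)CC[C@H]2[C@H](O)C1=O | intermediate
27 | 3-methylbut-2-enoic acid (senecioic acid) | CC(C)=CC(=O)O | starting material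
28 | CNP0375730.3, (3R,4R,5R,7S,9S,10R)-7α-isopropenyl-4β,5β-dimethyl-9α-(3-methylbut-2-enoyloxy)-8-oxo-trans-decalin-3α-yl (E)-2-methylbut-2-enoate | C=C(C)[C@@H]1C[C@]2(C)[C@@H](C)[C@H](OC(=O)/C(C)=C/C)CC[C@H]2[C@H](OC(=O)C=C(C)C)C1=O | target

Total step count: 14. Longest linear sequence: 14 steps (the route is linear from 1).

Steps most likely to fail

Step 6. Ligand exchange at the vinyl group beside the quaternary C5 may be slower than consumption of the ester by the Grignard reagent or by the cyclohexene–titanium complex, so that ring A does not close. The fallback replaces the titanium cyclopropanol by a ketyl–olefin radical closure and sets out from 11. Reduction with i-Bu2AlH (CH2Cl2, −78 °C) gives the aldehyde F1. SmI2 with HMPA and t-BuOH in THF generates the C3 ketyl, which closes ring A in the 6-exo mode onto C4; reduction and protonation of the C15 radical leave the methyl group and give the 4-methyl-3-hydroxy octalin F2 as C3/C4 epimers. Swern oxidation gives the ketone F3, and KOH in MeOH, as in step 7, removes the silyl group and equilibrates C4 and C10, so that the route is rejoined at 15.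

Step 3. The small sp2 Grignard reagent may add to the carbonyl group instead of the enone terminus, or add in the conjugate sense with poor facial selectivity. The fallback replaces it by a silicon-substituted vinylaluminium reagent and sets out from 4. Hydroalumination of ethynyltrimethylsilane with i-Bu2AlH gives the 1-(trimethylsilyl)vinylaluminium reagent, which adds to 4 under catalysis by Cu(OTf)2 and a chiral sulfonate-bearing imidazolinium salt to give the silylvinyl ketone F4. Protodesilylation with CF3CO2H in CH2Cl2 at 0 °C then gives 7, where the route is rejoined.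

Step 12. The excess amide base may enolise or degrade the tiglate, the coupling may stall at the hindered enolate, and the new double bond may drift into conjugation. The fallback replaces enolate alkenylation by cross-coupling of an α-iodoenone and sets out from 23. Kinetic enolisation at −78 °C with LiN(SiMe3)2 (1.05 equiv) and Me3SiCl gives the C7=C8 silyl enol ether F5, and Saegusa oxidation with Pd(OAc)2 gives the C6=C7 enone F6. Iodine and pyridine give the 7-iodoenone F7, and Suzuki coupling with isopropenylboronic acid pinacol ester (PdCl2(dppf), K3PO4) gives the 7-isopropenyl enone F8. Conjugate reduction of the ring enone with [(Ph3P)CuH]6, followed by protonation at C7 to the equatorial isopropenyl ketone, returns to the route at 25.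

Further compounds

F1 | step 6 | 3-[(6R)-3,3-dimethoxy-6-methyl-2-(triethylsilyloxy)-6-vinylcyclohex-1-en-1-yl]propanal | O=CCCC1=C(O[Si](CC)(CC)CC)C(OC)(OC)CC[C@]1(C)C=C
F2 | step 6 | (5R)-8,8-dimethoxy-4,5-dimethyl-9-(triethylsilyloxy)-Δ9(10)-octalin-3-ol, C3/C4 epimers | OC1CCC2=C(O[Si](CC)(CC)CC)C(OC)(OC)CC[C@]2(C)C1C
F3 | step 6 | (5R)-8,8-dimethoxy-4,5-dimethyl-9-(triethylsilyloxy)-Δ9(10)-octalin-3-one, C4 epimers | O=C1CCC2=C(O[Si](CC)(CC)CC)C(OC)(OC)CC[C@]2(C)C1C
F4 | step 3 | (S)-2,2-dimethoxy-5-methyl-5-[1-(trimethylsilyl)vinyl]cyclohexan-1-one | C=C([Si](C)(C)C)[C@@]1(C)CCC(OC)(OC)C(=O)C1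
F5 | step 12 | C7=C8 trimethylsilyl enol ether of 23 | C[Si](C)(C)OC1=CC[C@]2(C)[C@@H](C)[C@H](OC(=O)/C(C)=C/C)CC[C@H]2[C@@H]1O[Si](C)(C)C(C)(C)C
F6 | step 12 | C6=C7 enone of 23 (9α-silyloxy-8-oxo-Δ6-octalin 3α-tiglate) | O=C1C=C[C@]2(C)[C@@H](C)[C@H](OC(=O)/C(C)=C/C)CC[C@H]2[C@@H]1O[Si](C)(C)C(C)(C)C
F7 | step 12 | 7-iodo derivative of enone F6 | O=C1C(I)=C[C@]2(C)[C@@H](C)[C@H](OC(=O)/C(C)=C/C)CC[C@H]2[C@@H]1O[Si](C)(C)C(C)(C)C
F8 | step 12 | 7-isopropenyl derivative of enone F6 | C=C(C)C1=C[C@]2(C)[C@@H](C)[C@H](OC(=O)/C(C)=C/C)CC[C@H]2[C@H](O[Si](C)(C)C(C)(C)C)C1=O
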